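**Plan**

- Retrosynthesis: the MOM ether on ring A and the diketone oxidation level are taken back first, to the silyl-protected benzoin 18. Ring B is then cut at C1–C2 and C5–C6 (retro-Diels–Alder/aromatisation) into bis-silyloxy diene 7 and terminal ynone 16. Ynone 16 is cut at the acyl–alkyne bond (Weinreb amide 14) and at the aryl–carbinol bond (aryllithium plus ethyl glyoxylate).
- Enabling feature: in ring B the prenyl-bearing C3 lies between the oxygenated C2 and C4, just as the α-carbon of acetoacetate lies between its two carbonyls. The acyl-bearing C1 with unsubstituted C6 and C5 corresponds to a terminal ynone.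
- Forward: methyl acetoacetate is C-prenylated and silylated twice (steps 1–3). Ring A is bought as 2-bromo-5-methoxyphenol and extended to ynone 16 (steps 4–8). Ring B, the only ring made, arises in step 9.
- End game: desilylation, oxidation of the acyloin to the dione, and MOM removal (steps 10–12).
- Stereochemistry: the target is achiral. The silyloxy carbinol carbon is carried as a racemate and becomes a carbonyl in step 11; the prenyl alkene has no geometry.

Key step: step 9

Remark: ethyl glyoxylate 10 is taken as the monomer, freshly distilled from its commercial toluene solution, and diene 7 is isolated without aqueous work-up and used at once.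

**Route**

Step 1
Reactants: 1 methyl acetoacetate; 2 prenyl bromide
Product: 4 methyl 2-acetyl-5-methylhex-4-enoate (racemic), via sodium enolate 3 (not isolated)
Conditions: NaH, THF, 0 °C; then 2 (slightly less than 1 equiv), 0 → 20 °C
Reagents that add atoms: none
Why: Acetoacetic ester alkylation, in which the stabilised sodium enolate is C-alkylated by the allylic bromide in an SN2 reaction, with a small excess of 1 holding back dialkylation.

Step 2
Reactants: 4 methyl 2-acetyl-5-methylhex-4-enoate
Product: 5 methyl 5-methyl-2-[1-(trimethylsilyloxy)ethylidene]hex-4-enoate (E/Z mixture)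
Conditions: Me3SiCl, Et3N, toluene, 20 °C; filtration under argon
Reagents that add atoms: chlorotrimethylsilane, C[Si](C)(C)Cl
Why: O-Silylation of the enolisable β-keto ester (first stage of the Chan-type bis-silyl diene preparation) should give the conjugated silyl enol ether, and any non-conjugated enol ether isomer converges on the same dienolate in step 3.

Step 3
Reactants: 5 methyl 5-methyl-2-[1-(trimethylsilyloxy)ethylidene]hex-4-enoate
Product: 7 1-methoxy-2-(3-methylbut-2-enyl)-1,3-bis(trimethylsilyloxy)buta-1,3-diene (ketene acetal geometry unassigned), via lithium dienolate 6 (not isolated)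
Conditions: LiN(i-Pr)2, THF, −78 °C; then Me3SiCl, −78 → 20 °C; pentane, filtration, no aqueous work-up
Reagents that add atoms: chlorotrimethylsilane, C[Si](C)(C)Cl
Why: Kinetic γ-deprotonation of the vinylogous ester followed by O-silylation of the extended enolate (silyl ketene acetal formation) is the established access to 2-alkyl 1-alkoxy-1,3-bis(silyloxy)dienes; the prenyl CH2 is not ester-stabilised and should not compete.

Step 4
Reactants: 8 2-bromo-5-methoxyphenol
Product: 9 1-bromo-4-methoxy-2-(methoxymethoxy)benzene
Conditions: MOMCl, i-Pr2NEt, CH2Cl2, 0 → 20 °C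
Reagents that add atoms: chloromethyl methyl ether, COCCl
Why: O-Alkylation of the phenol with chloromethyl methyl ether (MOM protection) gives an acetal that tolerates the organolithium, Grignard, fluoride and oxidation steps.

Step 5
Reactants: 9 1-bromo-4-methoxy-2-(methoxymethoxy)benzene; 10 ethyl glyoxylate
Product: 12 ethyl 2-hydroxy-2-[4-methoxy-2-(methoxymethoxy)phenyl]acetate (racemic), via aryllithium 11 (not isolated)
Conditions: n-BuLi, THF, −78 °C; then cannulation into 10 (excess), THF, −78 °C; aq NH4Cl
Reagents that add atoms: none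
Why: Bromine–lithium exchange outruns deprotonation at −78 °C and the chelated aryllithium undergoes 1,2-addition to the aldehyde of the glyoxylate in preference to its ester; the new carbinol centre forms without control and is oxidised away later.

Step 6
Reactants: 12 ethyl 2-hydroxy-2-[4-methoxy-2-(methoxymethoxy)phenyl]acetate
Product: 13 ethyl 2-(tert-butyldimethylsilyloxy)-2-[4-methoxy-2-(methoxymethoxy)phenyl]acetate (racemic)
Conditions: TBSCl, imidazole, DMF, 20 °C
Reagents that add atoms: tert-butyldimethylsilyl chloride, CC(C)(C)[Si](C)(C)Cl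
Why: Silyl ether formation under Corey conditions protects the secondary benzylic alcohol through amide formation, Grignard addition and the dilute-acid work-up of step 9.

Step 7
Reactants: 13 ethyl 2-(tert-butyldimethylsilyloxy)-2-[4-methoxy-2-(methoxymethoxy)phenyl]acetate
Product: 14 2-(tert-butyldimethylsilyloxy)-N-methoxy-2-[4-methoxy-2-(methoxymethoxy)phenyl]-N-methylacetamide (racemic)
Conditions: MeNH(OMe)·HCl, i-PrMgCl, THF, −20 → 0 °C; aq NH4Cl
Reagents that add atoms: N,O-dimethylhydroxylamine hydrochloride, CNOC.Cl
Why: Aminolysis of the ester by the magnesium amide of N,O-dimethylhydroxylamine (Weinreb amide formation from an ester) proceeds at low temperature and is routine for α-silyloxy esters.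

Step 8
Reactants: 14 2-(tert-butyldimethylsilyloxy)-N-methoxy-2-[4-methoxy-2-(methoxymethoxy)phenyl]-N-methylacetamide
Product: 16 1-(tert-butyldimethylsilyloxy)-1-[4-methoxy-2-(methoxymethoxy)phenyl]but-3-yn-2-one (racemic), via magnesium hemiaminal chelate 15 (not isolated)
Conditions: HC≡CMgBr, THF, −78 → 0 °C; then poured into cold 1 M aq HCl
Reagents that add atoms: ethynylmagnesium bromide, C#C[Mg]Br
Why: Weinreb ketone synthesis, in which the chelated tetrahedral adduct 15 resists a second addition and releases the terminal ynone only on the cold acidic quench, which also protonates the liberated amine before it can add to the ynone.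

Step 9
Reactants: 7 1-methoxy-2-(3-methylbut-2-enyl)-1,3-bis(trimethylsilyloxy)buta-1,3-diene (excess); 16 1-(tert-butyldimethylsilyloxy)-1-[4-methoxy-2-(methoxymethoxy)phenyl]but-3-yn-2-one
Product: 18 2-(tert-butyldimethylsilyloxy)-1-[2,4-dihydroxy-3-(3-methylbut-2-enyl)phenyl]-2-[4-methoxy-2-(methoxymethoxy)phenyl]ethan-1-one (racemic), via cycloadduct 17 (not isolated)
Conditions: toluene, −78 → 20 °C (45 °C if needed); then 1 M aq HCl, THF, 0 °C
Reagents that add atoms: none
Why: The electron-rich diene 7 and the electron-poor terminal ynone 16 should combine in a normal-electron-demand [4+2] cycloaddition in which the unsubstituted CH2 terminus, carrying the largest HOMO coefficient, bonds to the terminal (β) alkyne carbon and the ketene acetal carbon bonds to the α carbon, giving the cyclohexa-1,4-diene mixed ketal 17. Dilute acid then cleaves the ketal silyl ether, the hemiketal expels methanol, the enol silyl ether is hydrolysed and the cyclohexadienone tautomerises to the resorcinol, so the acyl group ends up next to the C2 hydroxyl and the prenyl group sits at C3 between both oxygens. The closest known reaction type is the Diels–Alder/aromatisation of 1-alkoxy-1,3-bis(silyloxy)buta-1,3-dienes (Chan- and Brassard-type dienes, 2-alkyl members included) with acetylenic esters and ketones to give resorcinol derivatives. Ring B closes in an intermolecular six-membered [4+2] mode that forms C1–C2 and C5–C6 in one operation, and no lasting stereocentre is created (the ketal carbon of 17 is lost on aromatisation and the silyloxy carbon is a racemic spectator). The step needs the stated regiochemistry and the [4+2] mode rather than a [3+3] Michael/aldol mode or carbonyl addition: the polarity match of the two partners dictates the first, and the absence of a Lewis acid, the prenyl group on the central diene carbon (which blocks aromatisation after C-attack there) and the bulky silyloxy(aryl)methyl group shielding the ketone should secure the second.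

Step 10
Reactants: 18 2-(tert-butyldimethylsilyloxy)-1-[2,4-dihydroxy-3-(3-methylbut-2-enyl)phenyl]-2-[4-methoxy-2-(methoxymethoxy)phenyl]ethan-1-one
Product: 19 1-[2,4-dihydroxy-3-(3-methylbut-2-enyl)phenyl]-2-hydroxy-2-[4-methoxy-2-(methoxymethoxy)phenyl]ethan-1-one (racemic)
Conditions: Bu4NF, AcOH, THF, 0 → 20 °C, argon
Reagents that add atoms: none
Why: Fluoride-mediated desilylation, buffered with AcOH to suppress base-induced autoxidation; an acyloin shift would be harmless because both acyloin isomers oxidise to the same dione.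

Step 11
Reactants: 19 1-[2,4-dihydroxy-3-(3-methylbut-2-enyl)phenyl]-2-hydroxy-2-[4-methoxy-2-(methoxymethoxy)phenyl]ethan-1-one
Product: 20 1-[2,4-dihydroxy-3-(3-methylbut-2-enyl)phenyl]-2-[4-methoxy-2-(methoxymethoxy)phenyl]ethane-1,2-dione
Conditions: Dess–Martin periodinane, CH2Cl2, 0 °C
Reagents that add atoms: none
Why: Dess–Martin oxidation of the activated benzylic α-hydroxy ketone to the 1,2-diketone should be fast, while the ring B phenols are deactivated by the para/ortho acyl group and the intramolecular hydrogen bond.

Step 12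
Reactants: 20 1-[2,4-dihydroxy-3-(3-methylbut-2-enyl)phenyl]-2-[4-methoxy-2-(methoxymethoxy)phenyl]ethane-1,2-dione
Product: 21 licoagrodione, 1-[2,4-dihydroxy-3-(3-methylbut-2-enyl)phenyl]-2-(2-hydroxy-4-methoxyphenyl)ethane-1,2-dione
Conditions: 3 M aq HCl, MeOH, 20 °C
Reagents that add atoms: none
Why: Acid-catalysed acetal solvolysis (MOM removal), assisted by the ortho carbonyl, is run at ambient temperature so that the prenyl side chain does not cyclise onto a neighbouring phenol, as is usual for prenylated phenolic ketones.

**Compound list**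

1 | methyl acetoacetate | COC(=O)CC(C)=O | starting material
2 | prenyl bromide (1-bromo-3-methylbut-2-ene) | CC(C)=CCBr | starting material
3 | sodium enolate of methyl acetoacetate | COC(=O)C=C(C)[O-].[Na+] | intermediate
4 | methyl 2-acetyl-5-methylhex-4-enoate (racemic) | COC(=O)C(CC=C(C)C)C(C)=O | intermediate
5 | methyl 5-methyl-2-[1-(trimethylsilyloxy)ethylidene]hex-4-enoate (E/Z mixture) | COC(=O)C(CC=C(C)C)=C(C)O[Si](C)(C)C | intermediate
6 | lithium 1-methoxy-2-(3-methylbut-2-enyl)-3-(trimethylsilyloxy)buta-1,3-dien-1-olate | C=C(O[Si](C)(C)C)C(CC=C(C)C)=C(OC)[O-].[Li+] | intermediate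
7 | 1-methoxy-2-(3-methylbut-2-enyl)-1,3-bis(trimethylsilyloxy)buta-1,3-diene (geometry unassigned) | C=C(O[Si](C)(C)C)C(CC=C(C)C)=C(OC)O[Si](C)(C)C | intermediate
8 | 2-bromo-5-methoxyphenol | COc1ccc(Br)c(O)c1 | starting material
9 | 1-bromo-4-methoxy-2-(methoxymethoxy)benzene | COCOc1cc(OC)ccc1Br | intermediate
10 | ethyl glyoxylate | CCOC(=O)C=O | starting material
11 | [4-methoxy-2-(methoxymethoxy)phenyl]lithium | COCOc1cc(OC)ccc1[Li] | intermediate
12 | ethyl 2-hydroxy-2-[4-methoxy-2-(methoxymethoxy)phenyl]acetate (racemic) | CCOC(=O)C(O)c1ccc(OC)cc1OCOC | intermediate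
13 | ethyl 2-(tert-butyldimethylsilyloxy)-2-[4-methoxy-2-(methoxymethoxy)phenyl]acetate (racemic) | CCOC(=O)C(O[Si](C)(C)C(C)(C)C)c1ccc(OC)cc1OCOC | intermediate
14 | 2-(tert-butyldimethylsilyloxy)-N-methoxy-2-[4-methoxy-2-(methoxymethoxy)phenyl]-N-methylacetamide (racemic) | CON(C)C(=O)C(O[Si](C)(C)C(C)(C)C)c1ccc(OC)cc1OCOC | intermediate
15 | bromomagnesium hemiaminal chelate (tetrahedral adduct of 14 and ethynylmagnesium bromide) | C#CC(O[Mg]Br)(N(C)OC)C(O[Si](C)(C)C(C)(C)C)c1ccc(OC)cc1OCOC | intermediate
16 | 1-(tert-butyldimethylsilyloxy)-1-[4-methoxy-2-(methoxymethoxy)phenyl]but-3-yn-2-one (racemic) | C#CC(=O)C(O[Si](C)(C)C(C)(C)C)c1ccc(OC)cc1OCOC | intermediate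
17 | 2-(tert-butyldimethylsilyloxy)-1-[6-methoxy-5-(3-methylbut-2-enyl)-4,6-bis(trimethylsilyloxy)cyclohexa-1,4-dien-1-yl]-2-[4-methoxy-2-(methoxymethoxy)phenyl]ethan-1-one (diastereomer mixture) | COC1(O[Si](C)(C)C)C(CC=C(C)C)=C(O[Si](C)(C)C)CC=C1C(=O)C(O[Si](C)(C)C(C)(C)C)c1ccc(OC)cc1OCOC | intermediate
18 | 2-(tert-butyldimethylsilyloxy)-1-[2,4-dihydroxy-3-(3-methylbut-2-enyl)phenyl]-2-[4-methoxy-2-(methoxymethoxy)phenyl]ethan-1-one (racemic) | COCOc1cc(OC)ccc1C(O[Si](C)(C)C(C)(C)C)C(=O)c1ccc(O)c(CC=C(C)C)c1O | intermediate
19 | 1-[2,4-dihydroxy-3-(3-methylbut-2-enyl)phenyl]-2-hydroxy-2-[4-methoxy-2-(methoxymethoxy)phenyl]ethan-1-one (racemic) | COCOc1cc(OC)ccc1C(O)C(=O)c1ccc(O)c(CC=C(C)C)c1O | intermediate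
20 | 1-[2,4-dihydroxy-3-(3-methylbut-2-enyl)phenyl]-2-[4-methoxy-2-(methoxymethoxy)phenyl]ethane-1,2-dione | COCOc1cc(OC)ccc1C(=O)C(=O)c1ccc(O)c(CC=C(C)C)c1O | intermediate
21 | licoagrodione | COc1ccc(C(=O)C(=O)c2ccc(O)c(CC=C(C)C)c2O)c(O)c1 | target

**Step count and risks**

Total: 12 steps. Longest linear sequence: 9 steps (steps 4–12); the diene branch (steps 1–3) joins at step 9.

Steps most likely to fail:

1. Step 9. The crowded diene may be protodesilylated faster than it cycloadds, the reaction may stop at an open-chain Michael adduct, or the ketene acetal may attack the ketone carbonyl.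
Fallback: it sets out from Weinreb amide 14 and returns at target 21, building ring B from a resorcinol instead of de novo. Commercial 1,3-bis(methoxymethoxy)benzene F1 is lithiated between the two acetal oxygens (n-BuLi, THF, 0 °C) to [2,6-bis(methoxymethoxy)phenyl]lithium F2, which is alkylated with prenyl bromide 2 (CuBr·SMe2 catalyst) to 1,3-bis(methoxymethoxy)-2-(3-methylbut-2-enyl)benzene F3. A second directed ortho-lithiation (n-BuLi, TMEDA, THF, 0 °C) gives [2,4-bis(methoxymethoxy)-3-(3-methylbut-2-enyl)phenyl]lithium F4, which adds to 14 to give the tris-MOM silyl benzoin ether F5. Bu4NF/AcOH should give the tris-MOM hydroxy ketone F6, Dess–Martin periodinane the tris-MOM dione F7, and 3 M aq HCl in MeOH should remove all three MOM groups to give 21.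

2. Step 11. Ligand exchange of the periodinane at the free ring B phenols may lead to oxidative degradation of the resorcinol in competition with carbinol oxidation.
Fallback: it sets out from 18 and returns at 20, with the phenols capped during the oxidation. Ac2O, pyridine and DMAP should convert 18 into the diacetate silyl ether F8. HF·pyridine in THF should free the carbinol to give the hydroxy ketone diacetate F9. Dess–Martin periodinane should give the dione diacetate F10, and catalytic K2CO3 in MeOH at 0 °C should remove both aryl acetates to give 20.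

3. Step 12. Protonation of the prenyl alkene may lead to ring closure onto the C2 or C4 hydroxyl (chroman formation), or to addition of HCl or MeOH across the alkene, before the acetal is fully solvolysed.
Fallback: it sets out from 20 and returns at 21 without any protic acid. Me3SiOTf and 2,2′-bipyridyl in MeCN at 0 °C should transfer the ring A aryl oxygen from the acetal carbon to silicon, with the methoxymethyl cation trapped by bipyridyl, and silylate the two free phenols. This gives the tris(trimethylsilyl) ether of licoagrodione F11, which water hydrolyses during work-up to 21.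

**Further compounds**

F1 | step 9 | 1,3-bis(methoxymethoxy)benzene | COCOc1cccc(OCOC)c1
F2 | step 9 | [2,6-bis(methoxymethoxy)phenyl]lithium | COCOc1cccc(OCOC)c1[Li]
F3 | step 9 | 1,3-bis(methoxymethoxy)-2-(3-methylbut-2-enyl)benzene | COCOc1cccc(OCOC)c1CC=C(C)C
F4 | step 9 | [2,4-bis(methoxymethoxy)-3-(3-methylbut-2-enyl)phenyl]lithium | COCOc1ccc([Li])c(OCOC)c1CC=C(C)C
F5 | step 9 | 1-[2,4-bis(methoxymethoxy)-3-(3-methylbut-2-enyl)phenyl]-2-(tert-butyldimethylsilyloxy)-2-[4-methoxy-2-(methoxymethoxy)phenyl]ethan-1-one (racemic) | COCOc1cc(OC)ccc1C(O[Si](C)(C)C(C)(C)C)C(=O)c1ccc(OCOC)c(CC=C(C)C)c1OCOC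
F6 | step 9 | 1-[2,4-bis(methoxymethoxy)-3-(3-methylbut-2-enyl)phenyl]-2-hydroxy-2-[4-methoxy-2-(methoxymethoxy)phenyl]ethan-1-one (racemic) | COCOc1cc(OC)ccc1C(O)C(=O)c1ccc(OCOC)c(CC=C(C)C)c1OCOC
F7 | step 9 | 1-[2,4-bis(methoxymethoxy)-3-(3-methylbut-2-enyl)phenyl]-2-[4-methoxy-2-(methoxymethoxy)phenyl]ethane-1,2-dione | COCOc1cc(OC)ccc1C(=O)C(=O)c1ccc(OCOC)c(CC=C(C)C)c1OCOC
F8 | step 11 | 4-{2-(tert-butyldimethylsilyloxy)-2-[4-methoxy-2-(methoxymethoxy)phenyl]acetyl}-2-(3-methylbut-2-enyl)-1,3-phenylene diacetate (racemic) | COCOc1cc(OC)ccc1C(O[Si](C)(C)C(C)(C)C)C(=O)c1ccc(OC(C)=O)c(CC=C(C)C)c1OC(C)=O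
F9 | step 11 | 4-{2-hydroxy-2-[4-methoxy-2-(methoxymethoxy)phenyl]acetyl}-2-(3-methylbut-2-enyl)-1,3-phenylene diacetate (racemic) | COCOc1cc(OC)ccc1C(O)C(=O)c1ccc(OC(C)=O)c(CC=C(C)C)c1OC(C)=O
F10 | step 11 | 4-{2-[4-methoxy-2-(methoxymethoxy)phenyl]-2-oxoacetyl}-2-(3-methylbut-2-enyl)-1,3-phenylene diacetate | COCOc1cc(OC)ccc1C(=O)C(=O)c1ccc(OC(C)=O)c(CC=C(C)C)c1OC(C)=O
F11 | step 12 | tris(trimethylsilyl) ether of licoagrodione | COc1ccc(C(=O)C(=O)c2ccc(O[Si](C)(C)C)c(CC=C(C)C)c2O[Si](C)(C)C)c(O[Si](C)(C)C)c1
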